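**Assumption:** (R)-2-methylbutan-1-ol and (R)-lactic acid are bought as single enantiomers, and the acidic C8a hydrogen (α to the C8 ketone, γ to the C6 enone) is taken to equilibrate under mild base to the (8aR) epimer, in which 8a-H and the 7-oxygen are cis and pseudo-axial while 7-CH3 and C1 are pseudo-equatorial.

Atom labels C1–C8a follow the isochromene numbering of the target (O2 is the ring oxygen). Ring A is the carbocycle, ring B the pyran.

## Retrosynthetic overview

1. Target ⇐ O-acetylation of the 7-hydroxy bicycle; C8a–H is the last centre fixed, by enolate protonation and equilibration.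
2. Both rings ⇐ one anionic cascade of an (R)-lactate-derived dioxolanone enolate with a 3-chloro-4-alkynyl-5,6-dihydropyran-2-one: C6–C7 acylation opens the lactone, the freed C1 alkoxide closes ring B first (O2–C3), then a vinylogous Dieckmann closure (C8a–C8) forms ring A.
3. Alkynyl lactone ⇐ Sonogashira coupling of a chloro triflyloxy lactone (from methyl acetoacetate and formaldehyde) with the (R)-dienyne.
4. Dienyne ⇐ (R)-2-methylbutan-1-ol by oxidation/Wittig and Horner–Wadsworth–Emmons olefination.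
5. C7 ⇐ (R)-lactic acid through the cis tert-butyl dioxolanone (self-regeneration of stereocentres).

## Route

Step 1
Reactants: 1 (R)-2-methylbutan-1-ol; 2 2-(triphenylphosphoranylidene)propanal
Product: 4 (2E,4R)-2,4-dimethylhex-2-enal, via (R)-2-methylbutanal 3 (not isolated)
Conditions: TEMPO (1 mol%), KBr (10 mol%), NaOCl, NaHCO3, CH2Cl2/H2O, 0 °C; dried organic phase, then 2, toluene, 80 °C
Reagents that add atoms: none
Why: TEMPO/NaOCl (Anelli) oxidation gives the α-chiral aldehyde without epimerisation and the stabilised ylide then gives the (E)-trisubstituted enal by Wittig olefination under neutral conditions; no new stereocentre is formed and the (R) centre of 1 is carried through.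

Step 2
Reactants: 4 (2E,4R)-2,4-dimethylhex-2-enal; 5 diethyl [3-(trimethylsilyl)prop-2-yn-1-yl]phosphonate
Product: 7 (3E,5E,7R)-5,7-dimethylnona-3,5-dien-1-yne, via TMS-dienyne 6 (not isolated)
Conditions: 5, LiN(SiMe3)2, THF, −78 °C; 4, −78 → 0 °C; then MeOH, K2CO3 (0.2 equiv), 23 °C
Reagents that add atoms: none
Why: Horner–Wadsworth–Emmons olefination with the lithiated propargylic phosphonate adds to the aldehyde carbonyl and gives the (E)-alkene (expected E:Z about 10:1, minor isomer removed on silica), after which K2CO3/MeOH cleaves the C–Si bond; no stereocentre is formed.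

Step 3
Reactants: 8 methyl acetoacetate
Product: 10 4-hydroxy-5,6-dihydro-2H-pyran-2-one, via methyl 5-hydroxy-3-oxopentanoate 9 (not isolated)
Conditions: NaH, THF, 0 °C; n-C4H9Li, 0 °C; (CH2O)n, 0 → 23 °C; then aq. NaOH, 23 °C; aq. HCl to pH 1
Reagents that add atoms: paraformaldehyde (as formaldehyde), C=O
Why: The Weiler dianion of 8 reacts with formaldehyde only at the terminal carbon (aldol addition) and hydroxide then drives lactonisation to the stable enolate of the β-keto lactone; no stereocentre is formed.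

Step 4
Reactants: 10 4-hydroxy-5,6-dihydro-2H-pyran-2-one
Product: 11 3-chloro-4-hydroxy-5,6-dihydro-2H-pyran-2-one
Conditions: N-chlorosuccinimide (1.0 equiv), CH2Cl2, 0 → 23 °C
Reagents that add atoms: N-chlorosuccinimide, O=C1CCC(=O)N1Cl
Why: Electrophilic α-chlorination of the cyclic 1,3-dicarbonyl enol with one equivalent of reagent occurs only at C3 between the two carbonyl groups; no stereocentre is formed.

Step 5
Reactants: 11 3-chloro-4-hydroxy-5,6-dihydro-2H-pyran-2-one
Product: 12 3-chloro-2-oxo-5,6-dihydro-2H-pyran-4-yl trifluoromethanesulfonate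
Conditions: Tf2O, Et3N, CH2Cl2, −78 °C
Reagents that add atoms: trifluoromethanesulfonic anhydride, O=S(=O)(OS(=O)(=O)C(F)(F)F)C(F)(F)F
Why: O-sulfonylation of the acidic enol gives the vinyl triflate, whose C–O bond is β to the lactone carbonyl and so activated for cross-coupling; no stereocentre is formed.

Step 6
Reactants: 12 3-chloro-2-oxo-5,6-dihydro-2H-pyran-4-yl trifluoromethanesulfonate; 7 (3E,5E,7R)-5,7-dimethylnona-3,5-dien-1-yne
Product: 13 3-chloro-4-[(3E,5E,7R)-5,7-dimethylnona-3,5-dien-1-yn-1-yl]-5,6-dihydro-2H-pyran-2-one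
Conditions: PdCl2(PPh3)2 (3 mol%), CuI (6 mol%), i-Pr2NEt, THF, 23 °C
Reagents that add atoms: none
Why: Sonogashira coupling occurs at the β-triflate, which adds to zerovalent palladium far faster than the α-C–Cl bond, and the hindered amine cannot add to the enoate; no stereocentre is formed and the (E,E)-diene and the (R) centre are untouched.

Step 7
Reactants: 14 (R)-lactic acid; 15 pivalaldehyde
Product: 16 (2R,5R)-2-tert-butyl-5-methyl-1,3-dioxolan-4-one
Conditions: TsOH·H2O (cat.), H2SO4 (cat.), pentane, reflux, Dean–Stark; crystallisation from pentane/Et2O, −78 °C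
Reagents that add atoms: none
Why: Acid-catalysed acetalisation with azeotropic water removal (Seebach dioxolanone formation) gives mainly the cis acetal under thermodynamic control, so the acetal centre (2R) is set relative to the lactate centre and the cis isomer is purified by cold crystallisation.

Step 8
Reactants: 16 (2R,5R)-2-tert-butyl-5-methyl-1,3-dioxolan-4-one; 13 3-chloro-4-[(3E,5E,7R)-5,7-dimethylnona-3,5-dien-1-yn-1-yl]-5,6-dihydro-2H-pyran-2-one
Product: 19 (7R,8aR)-5-chloro-3-[(1E,3E,5R)-3,5-dimethylhepta-1,3-dien-1-yl]-7-hydroxy-7-methyl-1H-isochromene-6,8(7H,8aH)-dione, via ring-opened keto alkoxide 17 (not isolated), via pyranylidene ketone 18 (not isolated)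
Conditions: 16, LiN(i-Pr)2 (1.05 equiv), THF, −78 °C; 13, −78 → −20 °C; t-BuOH (1 equiv), −20 → 23 °C; aq. NH4Cl
Reagents that add atoms: none
Why: Proposed new method: the lithium enolate of 16 is acylated at the lactone carbonyl of 13 anti to the tert-butyl group (self-regeneration of stereocentres, which fixes C7 with retention of the lactate configuration; conjugate addition is blocked because the β-carbon is fully substituted and the α-carbon carries chlorine), the ring-opened C1 alkoxide 17 then adds in a 6-endo-dig oxa-Michael sense to C3 of the new enynone to close ring B (18), and after t-BuOH-mediated proton transfer the γ-carbanion at C8a attacks the dioxolanone carbonyl in a 6-(enolendo)-exo-trig vinylogous Dieckmann condensation that closes ring A, expels pivalaldehyde and ends in the stabilised vinylogous 1,3-diketone enolate, whose protonation at C8a is expected to give mainly the (8aR) epimer with 8a-H cis to the 7-oxygen; the closest known reaction types are the Claisen-type addition of lithium ester enolates to lactones, the base-mediated cyclisation of hydroxy ynones to dihydropyranones and the Dieckmann cyclisation of α-acyloxy esters.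

Step 9
Reactants: 19 (7R,8aR)-5-chloro-3-[(1E,3E,5R)-3,5-dimethylhepta-1,3-dien-1-yl]-7-hydroxy-7-methyl-1H-isochromene-6,8(7H,8aH)-dione
Product: 20 (7R,8aR)-5-chloro-3-[(1E,3E,5R)-3,5-dimethylhepta-1,3-dien-1-yl]-7-methyl-6,8-dioxo-6,7,8,8a-tetrahydro-1H-isochromen-7-yl acetate
Conditions: Ac2O (3 equiv), Et3N (3 equiv), DMAP (0.2 equiv), CH2Cl2, 0 → 23 °C; then MeOH, aq. NaHCO3, 23 °C
Reagents that add atoms: acetic anhydride, CC(=O)OC(C)=O
Why: In this DMAP-catalysed acylation any kinetically formed enol acetate passes its acetyl group to the neighbouring tertiary 7-OH by a 1,2-O→O acyl shift and leftover enol acetate is cleaved in the MeOH/NaHCO3 work-up, while the acidic C8a–H equilibrates under the amine base to the (8aR) epimer assumed above; C7 is untouched.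

## Compound list

1 | (R)-2-methylbutan-1-ol | CC[C@@H](C)CO | starting material
2 | 2-(triphenylphosphoranylidene)propanal | CC(C=O)=P(c1ccccc1)(c1ccccc1)c1ccccc1 | starting material
3 | (R)-2-methylbutanal | CC[C@@H](C)C=O | intermediate
4 | (2E,4R)-2,4-dimethylhex-2-enal | CC[C@@H](C)/C=C(C)/C=O | intermediate
5 | diethyl [3-(trimethylsilyl)prop-2-yn-1-yl]phosphonate | CCOP(=O)(CC#C[Si](C)(C)C)OCC | starting material
6 | TMS-dienyne, trimethyl[(3E,5E,7R)-5,7-dimethylnona-3,5-dien-1-yn-1-yl]silane | CC[C@@H](C)/C=C(C)/C=C/C#C[Si](C)(C)C | intermediate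
7 | (3E,5E,7R)-5,7-dimethylnona-3,5-dien-1-yne | CC[C@@H](C)/C=C(C)/C=C/C#C | intermediate
8 | methyl acetoacetate | COC(=O)CC(C)=O | starting material
9 | methyl 5-hydroxy-3-oxopentanoate | COC(=O)CC(=O)CCO | intermediate
10 | 4-hydroxy-5,6-dihydro-2H-pyran-2-one (enol of dihydro-2H-pyran-2,4(3H)-dione) | O=C1C=C(O)CCO1 | intermediate
11 | 3-chloro-4-hydroxy-5,6-dihydro-2H-pyran-2-one | O=C1OCCC(O)=C1Cl | intermediate
12 | 3-chloro-2-oxo-5,6-dihydro-2H-pyran-4-yl trifluoromethanesulfonate | O=C1OCCC(OS(=O)(=O)C(F)(F)F)=C1Cl | intermediate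
13 | 3-chloro-4-[(3E,5E,7R)-5,7-dimethylnona-3,5-dien-1-yn-1-yl]-5,6-dihydro-2H-pyran-2-one | CC[C@@H](C)/C=C(C)/C=C/C#CC1=C(Cl)C(=O)OCC1 | intermediate
14 | (R)-lactic acid | C[C@@H](O)C(=O)O | starting material
15 | pivalaldehyde | CC(C)(C)C=O | starting material
16 | (2R,5R)-2-tert-butyl-5-methyl-1,3-dioxolan-4-one | C[C@H]1O[C@@H](C(C)(C)C)OC1=O | intermediate
17 | ring-opened keto alkoxide, drawn as the alcohol: (2R,5S)-2-tert-butyl-5-[(2Z,6E,8E,10R)-2-chloro-3-(2-hydroxyethyl)-8,10-dimethyldodeca-2,6,8-trien-4-ynoyl]-5-methyl-1,3-dioxolan-4-one | C[C@@]1(C(=O)/C(Cl)=C(/C#C/C=C/C(C)=C/[C@H](C)CC)CCO)O[C@@H](C(C)(C)C)OC1=O | intermediate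
18 | pyranylidene ketone: (2R,5S)-2-tert-butyl-5-[(2Z)-2-chloro-2-{6-[(1E,3E,5R)-3,5-dimethylhepta-1,3-dien-1-yl]-2,3-dihydro-4H-pyran-4-ylidene}acetyl]-5-methyl-1,3-dioxolan-4-one | C[C@@]1(C(=O)/C(Cl)=C2/C=C(/C=C/C(C)=C/[C@H](C)CC)OCC2)O[C@@H](C(C)(C)C)OC1=O | intermediate
19 | (7R,8aR)-5-chloro-3-[(1E,3E,5R)-3,5-dimethylhepta-1,3-dien-1-yl]-7-hydroxy-7-methyl-1H-isochromene-6,8(7H,8aH)-dione | CC[C@@H](C)/C=C(C)/C=C/C1=CC2=C(Cl)C(=O)[C@](C)(O)C(=O)[C@H]2CO1 | intermediate
20 | (7R,8aR)-5-chloro-3-[(1E,3E,5R)-3,5-dimethylhepta-1,3-dien-1-yl]-7-methyl-6,8-dioxo-6,7,8,8a-tetrahydro-1H-isochromen-7-yl acetate | CC[C@@H](C)/C=C(C)/C=C/C1=CC2=C(Cl)C(=O)[C@](C)(OC(C)=O)C(=O)[C@H]2CO1 | target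

## Step count

Total: 9 steps. Longest linear sequence: 6 steps (8 → 10 → 11 → 12 → 13 → 19 → 20).

## Steps most likely to fail

**Step 8 (cascade).** The hindered enolate may deprotonate 13 at the γ-CH2, add to the alkyne terminus, or revert by retro-Claisen before the alkoxide is trapped.

Fallback, from 13 back to the route at 19, with the two rings closed in separate operations. Reduce 13 with (i-Bu)2AlH (CH2Cl2, −78 °C) to the lactol 3-chloro-4-[(3E,5E,7R)-5,7-dimethylnona-3,5-dien-1-yn-1-yl]-5,6-dihydro-2H-pyran-2-ol F1. DBU in THF opens F1 to the hydroxy enynal, which closes ring B by 6-endo oxa-Michael addition to the push-pull aldehyde (2Z)-2-chloro-2-{6-[(1E,3E,5R)-3,5-dimethylhepta-1,3-dien-1-yl]-2,3-dihydro-4H-pyran-4-ylidene}acetaldehyde F2. Aldol addition of the lithium enolate of 16 (LiN(i-Pr)2, THF, −78 °C; an aldehyde is attacked much faster than it is deprotonated, again anti to tert-butyl) gives the carbinol (2R,5S)-2-tert-butyl-5-[(2Z)-2-chloro-1-hydroxy-2-{6-[(1E,3E,5R)-3,5-dimethylhepta-1,3-dien-1-yl]-2,3-dihydro-4H-pyran-4-ylidene}ethyl]-5-methyl-1,3-dioxolan-4-one F3. MnO2 in CH2Cl2 oxidises this allylic carbinol to 18, now isolated, and LiOt-Bu (THF, 0 °C) effects the Dieckmann closure of ring A to 19.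

**Step 9 (acetylation and C8a).** The enol oxygen may be acetylated instead of the tertiary alcohol, or the C8a ratio may be poor.

Fallback, from 19 back to the route at 20. Acylate the triethylammonium enolate deliberately on oxygen (AcCl, Et3N, CH2Cl2, −78 °C) and isolate the enol acetate (7R)-5-chloro-3-[(1E,3E,5R)-3,5-dimethylhepta-1,3-dien-1-yl]-7-hydroxy-7-methyl-6-oxo-6,7-dihydro-1H-isochromen-8-yl acetate F4. Then trigger the 1,2-O→O acyl shift to the tertiary oxygen with catalytic DMAP in CH2Cl2 to reach 20. If the thermodynamic C8a ratio is unfavourable, replace equilibration by reagent-controlled kinetic protonation of the lithium enolate of 20 with 2,6-di-tert-butylphenol at −78 °C.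

**Step 2 (olefination).** The E:Z ratio may be insufficient, or the lithiated phosphonate may deprotonate the enal at the γ-position.

Fallback, from 4 back to the route at 7. Homologate 4 with (triphenylphosphoranylidene)acetaldehyde (toluene, 60 °C) to the dienal (2E,4E,6R)-4,6-dimethylocta-2,4-dienal F5, in which the new alkene is set (E) by the stabilised ylide. Then convert the aldehyde into the terminal alkyne with dimethyl (1-diazo-2-oxopropyl)phosphonate, K2CO3 and MeOH (Ohira–Bestmann) to give 7.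

Further compounds
F1 | step 8 | 3-chloro-4-[(3E,5E,7R)-5,7-dimethylnona-3,5-dien-1-yn-1-yl]-5,6-dihydro-2H-pyran-2-ol | CC[C@@H](C)/C=C(C)/C=C/C#CC1=C(Cl)C(O)OCC1
F2 | step 8 | (2Z)-2-chloro-2-{6-[(1E,3E,5R)-3,5-dimethylhepta-1,3-dien-1-yl]-2,3-dihydro-4H-pyran-4-ylidene}acetaldehyde | O=C/C(Cl)=C1/C=C(/C=C/C(C)=C/[C@H](C)CC)OCC1
F3 | step 8 | (2R,5S)-2-tert-butyl-5-[(2Z)-2-chloro-1-hydroxy-2-{6-[(1E,3E,5R)-3,5-dimethylhepta-1,3-dien-1-yl]-2,3-dihydro-4H-pyran-4-ylidene}ethyl]-5-methyl-1,3-dioxolan-4-one | C[C@@]1(C(O)/C(Cl)=C2/C=C(/C=C/C(C)=C/[C@H](C)CC)OCC2)O[C@@H](C(C)(C)C)OC1=O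
F4 | step 9 | (7R)-5-chloro-3-[(1E,3E,5R)-3,5-dimethylhepta-1,3-dien-1-yl]-7-hydroxy-7-methyl-6-oxo-6,7-dihydro-1H-isochromen-8-yl acetate | CC[C@@H](C)/C=C(C)/C=C/C1=CC2=C(Cl)C(=O)[C@](C)(O)C(OC(C)=O)=C2CO1
F5 | step 2 | (2E,4E,6R)-4,6-dimethylocta-2,4-dienal | CC[C@@H](C)/C=C(C)/C=C/C=O
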